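The free catalyst is single-handed, so it may couple the two substrates with the coupling partner at different rates, while the racemization catalyst interconverts the substrates. What you read in the product depends on what the product does next.

| flask | left-handed substrate | right-handed substrate | coupling partner | free catalyst | racemization catalyst | remark | time |
|---|---|---|---|---|---|---|---|
| amber | 18 mM | 18 mM | 28.6 mM | 75 µM | 25 µM | run made earlier |  |
| green | 29 mM | 29 mM | 28.6 mM | 75 µM | 25 µM | run made earlier |  |
| maple | 13 mM | 13 mM | 28.6 mM | 75 µM | 25 µM |  | 2.5 d |
| birch | 13 mM | 13 mM | 28.6 mM | 75 µM | 25 µM |  | 1.5 d |

| run | time / d | left-handed product / % | right-handed product / % |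
|---|---|---|---|
| amber | 0.417 | 15.8 | 15.9 |
| amber | 0.833 | 16.1 | 15.9 |
| amber | 1.25 | 16.3 | 16.6 |
| amber | 1.67 | 16.1 | 16.6 |
| amber | 2.00 | 16.7 | 15.7 |
| amber | 2.50 | 16.2 | 16.3 |
| amber | 3.00 | 16.3 | 16.3 |
| green | 0.167 | 11.9 | 11.9 |
| green | 0.500 | 13.0 | 12.8 |
| green | 0.833 | 13.1 | 12.8 |
| green | 1.25 | 12.9 | 13.3 |
| green | 1.67 | 12.3 | 12.4 |
| green | 2.50 | 12.6 | 13.0 |
| green | 3.00 | 12.3 | 12.6 |

(readings scatter by 0.3 percentage points)

- free catalyst is single-handed; left-handed substrate and right-handed substrate are mirror images of each other, charged as a racemate, each of them at the stated concentration
- an excess is the difference of the two amounts in percent of their sum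
- an excess is below zero if the other one leads

- the flask that ends with the higher excess of left-handed product over right-handed product in the product, or "neither" when 2 percentage points or less lies between them (maple / birch / neither)
- excess of left-handed product over right-handed product in the product at the end, maple
- excess of left-handed product over right-handed product in the product at the end, birch

Two extreme versions can be solved in the head. If the product's hand were locked, any excess made would stay; if it flipped at once, no excess would ever show. The real flask lies between, so follow the fraction of excess left. A single excess reading in green has a scatter of 1.78 %, and at 0.167 d the excess reads zero. Suppose a full excess stood at the start and at most twice that scatter remains. That takes 4.81 halvings, which gives h = 0.0347 d, my estimate, not a proven bound, of the longest half-life of a product excess that fits these readings. Product made later had less time, which would tighten h; a smaller start loosens it, but leaves less to lose.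

Birch is the tight case, with less time than maple. Green's product reads flat by 0.500 d. As a rough guess that birch's coupling is slower in step with its lower substrate charge, I stretch that time by the substrate ratio of 2.23, which gives 1.12 d, and with h the remaining time in birch leaves 0.0463 % of an excess standing at that moment. I therefore expect about zero in both flasks.

The forecast gives neither, with 0 % for maple and 0 % for birch: “Both maple and birch should therefore be racemic”. The flask gives neither, with 0 % for maple and 0 % for birch.

    coupling partner + free catalyst + left-handed substrate → free catalyst + left-handed product (k = 2.90 × 10⁵ /M²/h)
    left-handed product ⇌ right-handed product (k = 2.10 /h)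
    2 coupling partner → homo dimer (k = 23.0 /M/h)
    coupling partner + free catalyst + right-handed substrate → free catalyst + right-handed product (k = 29000 /M²/h)
    left-handed substrate + racemization catalyst ⇌ right-handed substrate + racemization catalyst, rate k5*[racemization catalyst]*[left-handed substrate] forward; the back reaction follows from the equilibrium constant (k = 2200 /M/h)

The selectivity factor is 10.0, yet the interconversion of the two products gives an excess a half-life of 0.165 h, shorter than the 1.15 h by which half of birch's left-handed coupling turnover is done. Birch has 89 % of that turnover behind it at 0.300 d, so that share has had at least 34.6 spans of h to lose its excess. The neighbour of birch charged with 0.30 mM of free catalyst gives its oldest product at most 43.2 spans of h and holds 30.7 % of right-handed product, with an excess of 0 %.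

The numbers in the tables come from a simulation on assumed constants.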